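**Retrosynthetic overview**

- Target 10 comes from 5,8-dihydroxyflavone 9 by methylation of the free 8-OH; the 5-OH is chelated to the C4 carbonyl and stays.
- 9 is disconnected at O1–C8a. The strategy rests on ring A: O5 and O8 are para to each other (a hydroquinone), and C8a is the unsubstituted ring carbon between C8 and the acyl-bearing C4a. The acylquinone of the open-chain 1,3-diketone 7 can therefore take up the enol oxygen at that carbon.
- 7 comes from acetophenone 4 and acid chloride 5 by C-aroylation of the acetophenone polyanion (C2–C3 bond of the flavone); 4 comes from methoxyhydroquinone 1 and acetic acid 2 by Friedel–Crafts acylation.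
- Ring order: rings A and B are bought; the pyranone ring C is the only ring formed, in step 3.

Key step: step 3

Remark: the target has no stereocentre and is achiral, so the request for a single enantiomer needs no stereocontrol; the route gives the one compound the SMILES describes.

**Step 1**
Reactants: 1 2-methoxybenzene-1,4-diol; 2 acetic acid
Product: 4 1-(2,5-dihydroxy-4-methoxyphenyl)ethanone, via difluoroboron chelate 3 (not isolated)
Conditions: BF3·OEt2 (3 equiv), AcOH, 90 °C, Ar; then H2O, 60 °C
Reagents that add atoms: none
Why: Friedel–Crafts (Nencki-type) C-acylation by the BF3–acetic acid complex should go to the one ring position that is ortho to a hydroxyl and para to the methoxy group, and the ketone is held as its O,O-difluoroboron chelate, which blocks a second acylation until water releases it.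

**Step 2**
Reactants: 4 1-(2,5-dihydroxy-4-methoxyphenyl)ethanone; 5 2,5-dimethoxybenzoyl chloride
Product: 7 1-(2,5-dihydroxy-4-methoxyphenyl)-3-(2,5-dimethoxyphenyl)propane-1,3-dione, via trilithium polyanion 6 (not isolated)
Conditions: LiHMDS (4.2 equiv), THF, −78 to −10 °C, Ar; then 5 (1.0 equiv), −78 °C to rt; cold 1 M HCl quench
Reagents that add atoms: none
Why: Claisen-type C-aroylation of a lithium polyanion, in which the enolate carbon is the most nucleophilic site of the trianion and the fourth equivalent of base takes up the acidic diketone as it forms, so one equivalent of acid chloride should suffice.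

**Step 3**
Reactants: 7 1-(2,5-dihydroxy-4-methoxyphenyl)-3-(2,5-dimethoxyphenyl)propane-1,3-dione
Product: 9 2-(2,5-dimethoxyphenyl)-5,8-dihydroxy-7-methoxy-4H-chromen-4-one, via acylbenzoquinone 8 (not isolated)
Conditions: undivided cell, graphite anode, Pt cathode, controlled potential at the first anodic wave (expected near +0.4 to +0.5 V vs Ag/AgCl, to be set by cyclic voltammetry), 2.0–2.2 F/mol, MeCN/aq. phosphate buffer pH 7 (1:1), about 10 mM, Ar, rt; then aq. Na2S2O4 wash, pH 4
Reagents that add atoms: none
Why: Proposed new method: anodic two-electron, two-proton oxidation of the hydroquinone ring of 7, which should be far easier to oxidise than the dimethoxyphenyl ring, should give acylbenzoquinone 8, whose ring CH between the acyl-bearing carbon and a quinone carbonyl is β to both the ring C=O and the side-chain C=O; the distal enol(ate) oxygen of the 1,3-diketone adds there and tautomerisation re-aromatises ring A as the 5,8-hydroquinone, so that O1–C8a forms with net loss of H2 at the cathode. The closest known reaction types are the anodic oxidation of hydroquinones and catechols in buffered aqueous acetonitrile with conjugate addition of 1,3-dicarbonyl compounds to the electrogenerated quinone, and the addition of O-nucleophiles to C3 of 2-acyl-1,4-benzoquinones. The pyranone ring closes in a 6-endo-trig oxa-Michael mode (equivalently an oxa-6π closure of the quinone-conjugated enol), and no stereocentre is formed. The step needs site selectivity for the carbon that becomes C8a: only the enol oxygen on the B-ring side can reach the quinone through a six-membered transition state, attack by the central carbon or by the inner oxygen would need a four-membered ring, and the other ring CH is part of a methoxy-deactivated vinylogous ester. It also needs the classical acid-driven cyclodehydration through the 2-hydroxyl, which would give the wrong 6,7-dioxygenated flavone, to stay silent; the neutral buffer at room temperature and the conversion of that hydroxyl into a quinone carbonyl should secure this. Over-oxidation of the product hydroquinone should be reversed at the cathode of the undivided cell and by the dithionite wash.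

**Step 4**
Reactants: 9 2-(2,5-dimethoxyphenyl)-5,8-dihydroxy-7-methoxy-4H-chromen-4-one
Product: 10 2-(2,5-dimethoxyphenyl)-5-hydroxy-7,8-dimethoxy-4H-chromen-4-one (5-hydroxy-7,8,2',5'-tetramethoxyflavone)
Conditions: Me2SO4 (1.05 equiv), K2CO3 (1.2 equiv), degassed acetone, 40 °C to reflux, Ar
Reagents that add atoms: dimethyl sulfate, COS(=O)(=O)OC
Why: Williamson ether synthesis, in which the 5-OH is locked in a hydrogen bond to the C4 carbonyl and is much less acidic and nucleophilic than the 8-OH, so one equivalent of dimethyl sulfate with mild base should alkylate O8 only.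

**Compound list**

1 | 2-methoxybenzene-1,4-diol (methoxyhydroquinone) | COc1cc(O)ccc1O | starting material
2 | acetic acid | CC(=O)O | starting material
3 | O,O-difluoroboron chelate of 1-(2,5-dihydroxy-4-methoxyphenyl)ethanone (boron bound to the 2-oxygen and the ketone oxygen) | CC1=[O+][B-](F)(F)Oc2cc(OC)c(O)cc21 | intermediate
4 | 1-(2,5-dihydroxy-4-methoxyphenyl)ethanone (2,5-dihydroxy-4-methoxyacetophenone) | CC(=O)c1cc(O)c(OC)cc1O | intermediate
5 | 2,5-dimethoxybenzoyl chloride | COc1ccc(OC)c(C(=O)Cl)c1 | starting material
6 | trilithium salt of 4 (2,5-diphenoxide and ketone enolate) | [Li+].[Li+].[Li+].C=C([O-])c1cc([O-])c(OC)cc1[O-] | intermediate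
7 | 1-(2,5-dihydroxy-4-methoxyphenyl)-3-(2,5-dimethoxyphenyl)propane-1,3-dione | COc1ccc(OC)c(C(=O)CC(=O)c2cc(O)c(OC)cc2O)c1 | intermediate
8 | 2-[3-(2,5-dimethoxyphenyl)-3-oxopropanoyl]-5-methoxy-1,4-benzoquinone | COc1ccc(OC)c(C(=O)CC(=O)C2=CC(=O)C(OC)=CC2=O)c1 | intermediate
9 | 2-(2,5-dimethoxyphenyl)-5,8-dihydroxy-7-methoxy-4H-chromen-4-one | COc1ccc(OC)c(-c2cc(=O)c3c(O)cc(OC)c(O)c3o2)c1 | intermediate
10 | 2-(2,5-dimethoxyphenyl)-5-hydroxy-7,8-dimethoxy-4H-chromen-4-one (5-hydroxy-7,8,2',5'-tetramethoxyflavone) | COc1ccc(OC)c(-c2cc(=O)c3c(O)cc(OC)c(OC)c3o2)c1 | target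

**Step count**

Total steps: 4. Longest linear sequence: 4 (1 → 4 → 7 → 9 → 10).

**Steps most likely to fail**

1. Step 3 (Proposed new method). The electrogenerated quinone may be consumed by intermolecular addition (water, or the diketone carbon of a second molecule) or by further oxidation faster than the intramolecular O–C closure, or the enol may stay locked in its hydrogen-bonded chelate and not reach the ring. The fallback builds the 5,8-hydroquinone by para-hydroxylation of a 5-hydroxyflavone and uses known chemistry only. It sets out from 5 and returns at 9. Purchased 1-(2,6-dihydroxy-4-methoxyphenyl)ethanone F1 is converted into its polyanion with LiHMDS (4 equiv, THF, −78 °C) and C-aroylated with 5 to give 1-(2,6-dihydroxy-4-methoxyphenyl)-3-(2,5-dimethoxyphenyl)propane-1,3-dione F2. Cyclodehydration with catalytic H2SO4 in AcOH at 95 °C gives 2-(2,5-dimethoxyphenyl)-5-hydroxy-7-methoxy-4H-chromen-4-one F3. Elbs persulfate oxidation (K2S2O8, aq. KOH/pyridine, 15–20 °C) puts oxygen para to the 5-hydroxyl and gives the potassium 8-sulfate F4, which is hydrolysed without isolation (aq. HCl, Na2SO3, 90 °C) to 9.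

2. Step 2. O-aroylation of the unchelated 5-phenoxide may compete with C-aroylation, polyanion formation may be incomplete, and the electron-rich hydroquinone trianion may be oxidised by traces of air. The fallback is a Baker–Venkataraman sequence that sets out from 4 (with 5) and returns at 7. Acylation of both hydroxyls with 5 (2.2 equiv, pyridine, DMAP, rt) gives 2-acetyl-5-methoxy-1,4-phenylene bis(2,5-dimethoxybenzoate) F5. Powdered KOH in pyridine at 50 °C moves the ortho ester onto the methyl ketone carbon and gives 1-[5-(2,5-dimethoxybenzoyloxy)-2-hydroxy-4-methoxyphenyl]-3-(2,5-dimethoxyphenyl)propane-1,3-dione F6. Saponification of the remaining ester (aq. NaOH/THF, rt, Ar, then mild acidification) gives 7.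

3. Step 4. Methylation may run on to the chelated O5, or the 5,8-hydroquinone may be oxidised under base before it is alkylated. The fallback methylates exhaustively and then demethylates selectively; it sets out from 9 and returns at 10. Excess Me2SO4 and K2CO3 in refluxing acetone give 2-(2,5-dimethoxyphenyl)-5,7,8-trimethoxy-4H-chromen-4-one F7. BCl3 (1.5 equiv, CH2Cl2, −78 to 0 °C) then cleaves only the 5-methyl ether, which is peri to the carbonyl and chelation-activated, and aqueous work-up gives 10.

**Further compounds**

F1 | step 3 | 1-(2,6-dihydroxy-4-methoxyphenyl)ethanone (purchased) | CC(=O)c1c(O)cc(OC)cc1O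
F2 | step 3 | 1-(2,6-dihydroxy-4-methoxyphenyl)-3-(2,5-dimethoxyphenyl)propane-1,3-dione | COc1ccc(OC)c(C(=O)CC(=O)c2c(O)cc(OC)cc2O)c1
F3 | step 3 | 2-(2,5-dimethoxyphenyl)-5-hydroxy-7-methoxy-4H-chromen-4-one | COc1ccc(OC)c(-c2cc(=O)c3c(O)cc(OC)cc3o2)c1
F4 | step 3 | potassium 2-(2,5-dimethoxyphenyl)-5-hydroxy-7-methoxy-4-oxo-4H-chromen-8-yl sulfate | COc1ccc(OC)c(-c2cc(=O)c3c(O)cc(OC)c(OS(=O)(=O)[O-])c3o2)c1.[K+]
F5 | step 2 | 2-acetyl-5-methoxy-1,4-phenylene bis(2,5-dimethoxybenzoate) | CC(=O)c1cc(OC(=O)c2cc(OC)ccc2OC)c(OC)cc1OC(=O)c1cc(OC)ccc1OC
F6 | step 2 | 1-[5-(2,5-dimethoxybenzoyloxy)-2-hydroxy-4-methoxyphenyl]-3-(2,5-dimethoxyphenyl)propane-1,3-dione | COc1ccc(OC)c(C(=O)CC(=O)c2cc(OC(=O)c3cc(OC)ccc3OC)c(OC)cc2O)c1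
F7 | step 4 | 2-(2,5-dimethoxyphenyl)-5,7,8-trimethoxy-4H-chromen-4-one | COc1ccc(OC)c(-c2cc(=O)c3c(OC)cc(OC)c(OC)c3o2)c1
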